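## Structural features

The target is one fully substituted tetrahydrofuran ring (O1, C2 to C5) with 4-hydroxy-3,5-dimethoxyphenyl (syringyl) groups on C2 and C5 and hydroxymethyl groups on C3 and C4. No other ring is fused or bridged to it, and each arene is joined to the heterocycle by a single C–C bond. The four stereocentres C2, C3, C4 and C5 are contiguous, have the configuration 2R,3S,4S,5R, and every neighbouring pair is trans. A twofold axis therefore runs through O1 and the midpoint of C3–C4, and only two stereocentres are independent. The fragile elements are the two electron-rich free phenols and, above all, the benzylic C2–O1 and C5–O1 bonds. These are para-hydroxybenzyl ethers that ionise under acid, which permits epimerisation but also irreversible C-arylation to an aryltetralin. Free hydroxymethyl groups could capture a cation at C2 or C5, so they must be masked while such cations are present. The real difficulty is the absolute configuration of the C3–C4 pair and its relay to C2 and C5 under conditions the benzylic ethers survive. The key step uses the fact that C2 and C5 are each bonded to O1 and to one aryl carbon. With the aryl group removed each is an acetal carbon, so both C–aryl bonds can be made by oxocarbenium arylation of a C2-symmetric 2,5-dialkoxytetrahydrofuran.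

## Logic of the disconnections

14 to 13. No skeletal bond is cut; the two primary O–H groups are traced back to O–Si bonds. The reason is that the hydroxymethyl oxygens must be inert and bulky during the cation chemistry that precedes. The gain is only that the next cut becomes permissible. The demand on the forward step is a desilylation that is neither acidic nor strongly basic, so that the phenolic benzylic ethers are left alone.

13 to 10 and two molecules of 11 (through 12). The bonds cut are C2–C(aryl) and C5–C(aryl). Each joins an acetal-level carbon to the para carbon of a phenol, which is the retron of a Friedel–Crafts arylation of a cyclic oxocarbenium ion. Both arenes leave as one commercial compound and two of the four stereocentres disappear, leaving a core with only the C3/C4 pair. The forward step must arylate twice, through carbon and para to the hydroxyl, each time trans to the neighbouring substituent, and must stop before the product ring is re-opened.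

10 to 8 (through 9). The two C–OMe bonds and the ring C–O bonds of 10 are traced back to the two aldehydes of 9, and each C=O to a terminal C=CH2 of 8. This removes the ring and leaves an acyclic, C2-symmetric diene whose only stereocentres are the future C3 and C4. The forward step must cleave both alkenes and close the bis-acetal without epimerising the α-carbons or eliminating the β-silyloxy groups. For that reason 9 is not isolated.

8 to 7. The two O–Si bonds are cut. The silyl group is chosen to withstand acidic alcohol and a boron Lewis acid and to add steric bias next to C2 and C5. The forward step is routine.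

7 to 6. The two CH2–OH carbons are traced back to imide carbonyls, with C–N bonds to two molecules of auxiliary 2. This places the stereocentres α to an activating group that can be used to form them. The forward reduction must not epimerise these doubly activated positions or move the double bonds.

6 to two molecules of 4 (through 5). The central C–C bond, the future C3–C4 bond, is cut into two identical halves. This is the only skeletal C–C bond formation apart from the key step, and it sets both independent stereocentres of the core. The forward step must couple the two α-carbons (not the γ-carbons) on the enolate face that the auxiliary leaves open, which requires the R-configured 2.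

4 to 1 and 2 (through 3). The N–acyl bond is cut to give two commercial compounds. The forward acylation must avoid migration of the β,γ-double bond.

## Other disconnections considered

Alternative 1: The ring is cut through O1–C2 and C3–C4 into a three-atom piece, vinyl epoxide A2, and a two-atom piece, arylidene malonate A3. In the forward sense Pd(PPh3)4, a zerovalent palladium complex, would ionise A2 to a π-allyl cation carrying an alkoxide. The alkoxide would add to A3, and the malonate anion so formed would close on the near allyl terminus to give tetrahydrofuran A1.
- In its favour: the ring and two bonds are made in one catalytic, convergent step under neutral conditions. The two aryl groups come from different partners, so unsymmetrical congeners would be accessible. On that point it is the better plan.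
- Against it here: A1 has the wrong substitution pattern. C3 is a quaternary gem-diester and C4 carries a vinyl group. One ester must be removed, which creates the C3 stereocentre only by a late protonation and passes through an ester enolate β to the ring oxygen (ring-opening by retro-oxa-Michael reaction is conceivable). The other ester must be reduced, the vinyl group cleaved and reduced, and the benzyl ethers removed.
- Absolute configuration would rest on enantiopure A2 and on a π-allyl intermediate that does not equilibrate.
- Structure: it treats C3 and C4 as different and ignores the twofold symmetry that the chosen plan exploits.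
- Mechanism: both plans rely on substrate control for the trans relationships, here through a reversible oxa-Michael addition, there through cation equilibration. On that point they are equal.
- Step economy: partner synthesis, annulation and four or five adjustments would make it clearly longer than seven steps.

Alternative 2: Both ring C–O bonds (O1–C2 and O1–C5) are cut and C2 is joined to C5, which leads to cyclobutane A5 with O1 coming from water. In the forward sense Ag2O would oxidise the bisphenol A5 by two electrons, the strained aryl-bearing C–C bond would break to a bis(quinone methide), water would add to one terminus and the new hydroxyl to the other, giving diester A4. Hydride reduction of both esters would then give the target.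
- In its favour: it is very short, since A5 would come from photodimerisation of methyl sinapate A6. It needs no protecting groups, stores the trans C3/C4 relationship in the cyclobutane, and uses the same twofold symmetry. On step count and protecting-group economy it is the better plan. In its use of symmetry and of reversible quinone-methide chemistry to reach the all-trans array it is the equal of the chosen plan.
- Against it here: a single enantiomer requires A5 as one enantiomer of the head-to-head, all-trans dimer. Control of regiochemistry, relative and absolute configuration in a cinnamate [2+2] photodimerisation needs a covalent template or a chiral sensitiser. That is harder to guarantee than an auxiliary-controlled enolate coupling.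
- The syringyl bis(quinone methide) could also be diverted by intramolecular C-arylation to an aryldihydronaphthalene, and the oxidant is stoichiometric silver.
- Mechanism: the chosen plan forms C–C bonds at C2 and C5 with an acid, this one forms C–O bonds with an oxidant. Both pass through the same kind of benzylic cation or quinone methide.
- Overall: the chosen plan is longer but places the control of absolute configuration in a better understood step.

Alternative 3: Only O1–C2 is cut, giving the open-chain carbinol A8. It has a free para-alkylphenol at the future C2 and a benzyl-protected aryl carbinol at C5. In the forward sense Ag2O would oxidise the para-alkylphenol to a quinone methide at C2 and the C5 hydroxyl would add to it (5-exo-trig) to give tetrahydrofuran A7. Hydrogenolysis and desilylation would then give the target.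
- In its favour: a single bond is formed under mild, neutral, oxidative conditions, so no Lewis acid meets the finished phenolic benzylic ether. On that point it is the better plan. C3, C4 and C5 are set beforehand, and two different aryl groups could be carried, which the present target does not need.
- Against it here: A8 is an acyclic chain with three contiguous stereocentres and two differently protected arenes. Each half must be built separately, with orthogonal phenol protection, so the linear sequence would be long.
- Structure: the symmetry of the target is not used.
- Mechanism: C2 is set by the neighbouring stereocentre in the ring-forming event, exactly as in the chosen plan. On that point they are equal.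
- Step economy: it cannot match seven steps.

Key step: step 6

Remark on the chemistry: the oxidative enolate coupling is assumed to follow the usual chelated Z-enolate model, with bond formation on the face remote from the benzyl group. On that basis the R-configured auxiliary 2 leads to the 3S,4S core; the S-configured auxiliary would lead to the enantiomer of the target.

## Route

Step 1
Reactants: 1 but-3-enoic acid; 2 (R)-4-benzyl-2-oxazolidinone
Product: 4 (R)-4-benzyl-3-(but-3-enoyl)oxazolidin-2-one, via but-3-enoic pivalic anhydride 3 (not isolated)
Conditions: t-BuCOCl, Et3N, THF, −20 °C; then LiCl, 2, −20 °C → rt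
Reagents that add atoms: none
Why: Mixed-anhydride N-acylation of an oxazolidinone assisted by LiCl: the nitrogen of 2 attacks the less hindered butenoyl carbonyl of 3; no strong base is present, which limits migration of the β,γ-double bond, and no stereocentre is formed.

Step 2
Reactants: 4 (R)-4-benzyl-3-(but-3-enoyl)oxazolidin-2-one (two molecules)
Product: 6 (4R,4'R)-3,3'-[(2S,3S)-2,3-divinylbutanedioyl]bis(4-benzyloxazolidin-2-one), via trichlorotitanium Z-dienolate 5 (not isolated)
Conditions: TiCl4, i-Pr2NEt, CH2Cl2, −78 °C → rt
Reagents that add atoms: none
Why: Oxidative homocoupling of a titanium imide enolate: soft enolisation gives the chelated Z-dienolate 5 of tetravalent titanium, which on warming passes one electron to the metal (trivalent titanium is released) and couples through its α-carbon, the position at which such metal dienolates react with electrophiles. Each α-carbon should bond on the face remote from the benzyl group of its auxiliary, so both new stereocentres form as S and the C2-symmetric 2S,3S isomer results; the mixture is not heated because 6 is a 3,4-diacylhexa-1,5-diene capable of Cope rearrangement.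

Step 3
Reactants: 6 (4R,4'R)-3,3'-[(2S,3S)-2,3-divinylbutanedioyl]bis(4-benzyloxazolidin-2-one)
Product: 7 (2S,3S)-2,3-divinylbutane-1,4-diol
Conditions: LiBH4, MeOH (1 equiv), Et2O, 0 °C
Reagents that add atoms: none
Why: Reductive cleavage of an N-acyloxazolidinone with LiBH4: hydride attacks the exocyclic imide carbonyl and reduces it to the primary alcohol while 2 is released for recovery; the medium is barely basic at 0 °C, so the α-stereocentres should neither epimerise nor lose their β,γ-unsaturation.

Step 4
Reactants: 7 (2S,3S)-2,3-divinylbutane-1,4-diol
Product: 8 (3S,4S)-3,4-bis[(tert-butyldiphenylsilyloxy)methyl]hexa-1,5-diene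
Conditions: TBDPSCl, imidazole, DMF, 0 °C → rt
Reagents that add atoms: tert-butyl(chloro)diphenylsilane, CC(C)(C)[Si](Cl)(c1ccccc1)c1ccccc1
Why: Routine silylation of primary alcohols; this silyl group is chosen because it should survive the acidic methanol of step 5 and the BF3·OEt2 of step 6 and is bulky enough to bias the arylation.

Step 5
Reactants: 8 (3S,4S)-3,4-bis[(tert-butyldiphenylsilyloxy)methyl]hexa-1,5-diene
Product: 10 (3S,4S)-3,4-bis[(tert-butyldiphenylsilyloxy)methyl]-2,5-dimethoxytetrahydrofuran (anomeric mixture), via dialdehyde 9 (not isolated)
Conditions: O3, CH2Cl2/MeOH, −78 °C; Me2S, −78 °C → rt; then camphorsulfonic acid (cat.), MeOH, 0 °C → rt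
Reagents that add atoms: ozone, [O-][O+]=O; methanol, CO
Why: Ozonolysis with reductive work-up, followed in the same flask by acid-catalysed cyclic acetal formation of the 1,4-dialdehyde (the reaction that turns succinaldehyde into 2,5-dimethoxytetrahydrofuran). Dialdehyde 9 never meets base or silica, which protects its α-stereocentres and prevents β-elimination of silanol; the two new acetal centres are uncontrolled and irrelevant because both are ionised in step 6.

Step 6
Reactants: 10 (3S,4S)-3,4-bis[(tert-butyldiphenylsilyloxy)methyl]-2,5-dimethoxytetrahydrofuran; 11 2,6-dimethoxyphenol (2.2 equiv)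
Product: 13 (2R,3S,4S,5R)-2,5-bis(4-hydroxy-3,5-dimethoxyphenyl)-3,4-bis[(tert-butyldiphenylsilyloxy)methyl]tetrahydrofuran, via monoaryl methyl acetal 12 (not isolated)
Conditions: BF3·OEt2, CH2Cl2, −78 → −20 °C
Reagents that add atoms: none
Why: BF3 binds one methoxy group of 10 and expels it, giving a five-membered cyclic oxocarbenium ion at C2; 11 attacks through C4, the only free position activated by its hydroxyl group (both ortho positions carry methoxy groups), and rearomatisation gives 12, after which the same sequence at C5 gives 13. Because 10 is C2-symmetric the two acetal carbons are equivalent and the order of the two events does not matter. The closest known reaction type is the Lewis-acid Friedel–Crafts C-arylation of 2-alkoxytetrahydrofurans (lactol methyl ethers) by phenols and alkoxyarenes; any O-aryl acetal formed first should rearrange to the C-aryl compound under the same acid. No ring is closed: the tetrahydrofuran of 10 is kept and two exocyclic C–C bonds are made. Each new stereocentre is controlled by its ring neighbour (C2 by C3, C5 by C4): the bulky arene should add anti to the adjacent silyloxymethyl group, and since those groups are trans the aryl groups end on opposite faces, giving the all-trans 2R,5R array. If stereoelectronically favoured inside attack gives some 2,3-cis isomer, the para-hydroxybenzylic C–O bond can re-ionise under BF3 and re-close, so the mixture should drain to the all-trans isomer, which is the most stable one. The step needs C-arylation para to the hydroxyl group (not O-arylation or attack at C3 of the phenol) and exactly two arylations; the free hydroxyl group, the blocked ortho positions, a small excess of 11 and low temperature with an early quench are what secure this.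

Step 7
Reactants: 13 (2R,3S,4S,5R)-2,5-bis(4-hydroxy-3,5-dimethoxyphenyl)-3,4-bis[(tert-butyldiphenylsilyloxy)methyl]tetrahydrofuran
Product: 14 [(2R,3S,4S,5R)-2,5-bis(4-hydroxy-3,5-dimethoxyphenyl)tetrahydrofuran-3,4-diyl]dimethanol
Conditions: Bu4NF, AcOH, THF, 0 °C → rt
Reagents that add atoms: none
Why: Fluoride-induced cleavage of silyl ethers, driven by Si–F bond formation; buffering with acetic acid keeps the phenols protonated, so neither quinone-methide formation nor aerial oxidation of a phenoxide is expected, and no stereocentre is touched.

## Compound list

1 | but-3-enoic acid | C=CCC(=O)O | starting material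
2 | (R)-4-benzyl-2-oxazolidinone | O=C1OC[C@@H](Cc2ccccc2)N1 | starting material
3 | but-3-enoic pivalic anhydride | C=CCC(=O)OC(=O)C(C)(C)C | intermediate
4 | (R)-4-benzyl-3-(but-3-enoyl)oxazolidin-2-one | C=CCC(=O)N1[C@H](Cc2ccccc2)COC1=O | intermediate
5 | trichlorotitanium Z-dienolate of 4, (R)-4-benzyl-3-[(1Z)-1-(trichlorotitaniooxy)buta-1,3-dien-1-yl]oxazolidin-2-one | C=C/C=C(\O[Ti](Cl)(Cl)Cl)N1[C@H](Cc2ccccc2)COC1=O | intermediate
6 | (4R,4'R)-3,3'-[(2S,3S)-2,3-divinylbutanedioyl]bis(4-benzyloxazolidin-2-one) | C=C[C@H](C(=O)N1[C@H](Cc2ccccc2)COC1=O)[C@H](C=C)C(=O)N1[C@H](Cc2ccccc2)COC1=O | intermediate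
7 | (2S,3S)-2,3-divinylbutane-1,4-diol | C=C[C@H](CO)[C@H](C=C)CO | intermediate
8 | (3S,4S)-3,4-bis[(tert-butyldiphenylsilyloxy)methyl]hexa-1,5-diene | C=C[C@H](CO[Si](c1ccccc1)(c1ccccc1)C(C)(C)C)[C@H](C=C)CO[Si](c1ccccc1)(c1ccccc1)C(C)(C)C | intermediate
9 | (2S,3S)-2,3-bis[(tert-butyldiphenylsilyloxy)methyl]butanedial | O=C[C@H](CO[Si](c1ccccc1)(c1ccccc1)C(C)(C)C)[C@H](C=O)CO[Si](c1ccccc1)(c1ccccc1)C(C)(C)C | intermediate
10 | (3S,4S)-3,4-bis[(tert-butyldiphenylsilyloxy)methyl]-2,5-dimethoxytetrahydrofuran, anomeric mixture | COC1OC(OC)[C@H](CO[Si](c2ccccc2)(c2ccccc2)C(C)(C)C)[C@H]1CO[Si](c1ccccc1)(c1ccccc1)C(C)(C)C | intermediate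
11 | 2,6-dimethoxyphenol | COc1cccc(OC)c1O | starting material
12 | (2R,3S,4S)-2-(4-hydroxy-3,5-dimethoxyphenyl)-5-methoxy-3,4-bis[(tert-butyldiphenylsilyloxy)methyl]tetrahydrofuran, C5 epimers | COc1cc([C@@H]2OC(OC)[C@H](CO[Si](c3ccccc3)(c3ccccc3)C(C)(C)C)[C@H]2CO[Si](c2ccccc2)(c2ccccc2)C(C)(C)C)cc(OC)c1O | intermediate
13 | (2R,3S,4S,5R)-2,5-bis(4-hydroxy-3,5-dimethoxyphenyl)-3,4-bis[(tert-butyldiphenylsilyloxy)methyl]tetrahydrofuran | COc1cc([C@@H]2O[C@@H](c3cc(OC)c(O)c(OC)c3)[C@H](CO[Si](c3ccccc3)(c3ccccc3)C(C)(C)C)[C@H]2CO[Si](c2ccccc2)(c2ccccc2)C(C)(C)C)cc(OC)c1O | intermediate
14 | [(2R,3S,4S,5R)-2,5-bis(4-hydroxy-3,5-dimethoxyphenyl)tetrahydrofuran-3,4-diyl]dimethanol | COc1cc([C@@H]2O[C@@H](c3cc(OC)c(O)c(OC)c3)[C@H](CO)[C@H]2CO)cc(OC)c1O | target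

## Step count and least certain steps

Total step count: 7. Longest linear sequence: 7 steps (1 to 14).

Step 6 (key step). What may go wrong:
- incomplete facial control, with arylation syn to the neighbouring silyloxymethyl group;
- acid-induced re-opening of the newly formed para-hydroxybenzylic ether, with capture of the cation by a third molecule of 11 or by the second aryl ring (cyclisation to an aryltetralin);
- O-arylation instead of C-arylation, or loss of a silyl ether on long exposure.

The route depends on equilibration helping without over-reaction taking over. Fallback, setting out from 8 and rejoining at 14: the polarity is reversed, so the arene is added as an organometallic to a carbonyl and the ring is closed by C–O bond formation. Ozonolysis of 8 in CH2Cl2 with PPh3 work-up would give 9, used crude and cold. The aryl bromide tert-butyl(4-bromo-2,6-dimethoxyphenoxy)dimethylsilane F1 (from commercial 4-bromo-2,6-dimethoxyphenol, TBSCl and imidazole) would be converted with Mg in THF into its Grignard reagent and added twice to 9 at −78 °C. This would give the 1,4-diaryl-1,4-diol (2S,3S)-1,4-bis[4-(tert-butyldimethylsilyloxy)-3,5-dimethoxyphenyl]-2,3-bis[(tert-butyldiphenylsilyloxy)methyl]butane-1,4-diol F2 as a mixture of carbinol epimers. Catalytic camphorsulfonic acid in CH2Cl2 at 0 °C should ionise one benzylic alcohol and close the ether with each aryl group trans to its neighbour, giving the tetrasilylated tetrahydrofuran (2R,3S,4S,5R)-2,5-bis[4-(tert-butyldimethylsilyloxy)-3,5-dimethoxyphenyl]-3,4-bis[(tert-butyldiphenylsilyloxy)methyl]tetrahydrofuran F3. Bu4NF/AcOH would then remove all four silyl groups to give 14.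

Step 2. What may go wrong:
- coupling through the γ-carbon of the delocalised dienolate or radical (α,γ- or γ,γ-dimers);
- a low preference for the chiral over the meso diastereomer, or for the expected face;
- low conversion, with protonation to the conjugated crotonyl imide;
- Cope rearrangement of 6 if it is warmed.

Fallback, setting out from 2 and rejoining at 10: a non-conjugated enolate is coupled and the double bonds are moved afterwards. Acylation of 2 with pent-4-enoic acid as in step 1 would give (R)-4-benzyl-3-(pent-4-enoyl)oxazolidin-2-one F4. Its lithium enolate (LiN(i-Pr)2, THF, −78 °C), oxidised with TiCl4 or PhI(OAc)2, belongs to the saturated 3-substituted propanoyl class for which this homocoupling is established. It should give (4R,4'R)-3,3'-[(2S,3S)-2,3-diallylbutanedioyl]bis(4-benzyloxazolidin-2-one) F5. LiBH4 reduction would give (2S,3S)-2,3-diallylbutane-1,4-diol F6, and silylation as in step 4 would give (4S,5S)-4,5-bis[(tert-butyldiphenylsilyloxy)methyl]octa-1,7-diene F7. Alkene isomerisation with RuHCl(CO)(PPh3)3 (cat.) in toluene at 80 °C would give (2E,4S,5S,6E)-4,5-bis[(tert-butyldiphenylsilyloxy)methyl]octa-2,6-diene F8. Ozonolysis and acidic methanol as in step 5 would then give 10 through 9.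

Step 5. What may go wrong:
- epimerisation or β-elimination while the dialdehyde is free;
- formation of open-chain dimethyl acetals in place of the cyclic bis-acetal;
- partial loss of a silyl ether in acidic methanol;
- attack of ozone on the silicon-bound phenyl rings.

Fallback, setting out from 8 and rejoining at 10: cleavage through glycols in place of ozonides. Dihydroxylation with OsO4 (cat.) and N-methylmorpholine N-oxide in acetone/water would give (3S,4S)-3,4-bis[(tert-butyldiphenylsilyloxy)methyl]hexane-1,2,5,6-tetraol F9 as a mixture of carbinol epimers. Glycol cleavage with Pb(OAc)4 in CH2Cl2/MeOH at 0 °C, followed directly by catalytic camphorsulfonic acid, would give 10 through 9 under anhydrous conditions.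

Step 3. What may go wrong:
- hydride attack at the ring carbonyl of the hindered imide, opening the auxiliary instead of releasing it;
- base-induced migration of the double bonds into conjugation, with loss of the stereocentres.

Fallback, setting out from 6 and rejoining at 7: hydrolysis before reduction. LiOH/H2O2 in THF/water at 0 °C would cleave the imides selectively at the exocyclic carbonyl to give (2S,3S)-2,3-divinylbutanedioic acid F10 and recovered 2. LiAlH4 in THF at 0 °C would then reduce the diacid to 7.

Step 1. What may go wrong: migration of the β,γ-double bond into conjugation during activation, through a ketene or an enolate. Fallback, setting out from 2 and rejoining at 6: the conjugated isomer is made on purpose. Deprotonation of 2 with n-BuLi in THF at −78 °C and acylation with (E)-but-2-enoyl chloride would give (R)-4-benzyl-3-[(E)-but-2-enoyl]oxazolidin-2-one F11. Its γ-deprotonation with TiCl4 and i-Pr2NEt should give the same dienolate 5, which then couples to 6 as in step 2.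

## Further compounds

F1 | step 6 | tert-butyl(4-bromo-2,6-dimethoxyphenoxy)dimethylsilane | COc1cc(Br)cc(OC)c1O[Si](C)(C)C(C)(C)C
F2 | step 6 | (2S,3S)-1,4-bis[4-(tert-butyldimethylsilyloxy)-3,5-dimethoxyphenyl]-2,3-bis[(tert-butyldiphenylsilyloxy)methyl]butane-1,4-diol, carbinol epimers | COc1cc(C(O)[C@H](CO[Si](c2ccccc2)(c2ccccc2)C(C)(C)C)[C@@H](CO[Si](c2ccccc2)(c2ccccc2)C(C)(C)C)C(O)c2cc(OC)c(O[Si](C)(C)C(C)(C)C)c(OC)c2)cc(OC)c1O[Si](C)(C)C(C)(C)C
F3 | step 6 | (2R,3S,4S,5R)-2,5-bis[4-(tert-butyldimethylsilyloxy)-3,5-dimethoxyphenyl]-3,4-bis[(tert-butyldiphenylsilyloxy)methyl]tetrahydrofuran | COc1cc([C@@H]2O[C@@H](c3cc(OC)c(O[Si](C)(C)C(C)(C)C)c(OC)c3)[C@H](CO[Si](c3ccccc3)(c3ccccc3)C(C)(C)C)[C@H]2CO[Si](c2ccccc2)(c2ccccc2)C(C)(C)C)cc(OC)c1O[Si](C)(C)C(C)(C)C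
F4 | step 2 | (R)-4-benzyl-3-(pent-4-enoyl)oxazolidin-2-one | C=CCCC(=O)N1[C@H](Cc2ccccc2)COC1=O
F5 | step 2 | (4R,4'R)-3,3'-[(2S,3S)-2,3-diallylbutanedioyl]bis(4-benzyloxazolidin-2-one) | C=CC[C@H](C(=O)N1[C@H](Cc2ccccc2)COC1=O)[C@H](CC=C)C(=O)N1[C@H](Cc2ccccc2)COC1=O
F6 | step 2 | (2S,3S)-2,3-diallylbutane-1,4-diol | C=CC[C@H](CO)[C@H](CC=C)CO
F7 | step 2 | (4S,5S)-4,5-bis[(tert-butyldiphenylsilyloxy)methyl]octa-1,7-diene | C=CC[C@H](CO[Si](c1ccccc1)(c1ccccc1)C(C)(C)C)[C@H](CC=C)CO[Si](c1ccccc1)(c1ccccc1)C(C)(C)C
F8 | step 2 | (2E,4S,5S,6E)-4,5-bis[(tert-butyldiphenylsilyloxy)methyl]octa-2,6-diene | C/C=C/[C@H](CO[Si](c1ccccc1)(c1ccccc1)C(C)(C)C)[C@H](/C=C/C)CO[Si](c1ccccc1)(c1ccccc1)C(C)(C)C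
F9 | step 5 | (3S,4S)-3,4-bis[(tert-butyldiphenylsilyloxy)methyl]hexane-1,2,5,6-tetraol, carbinol epimers | OCC(O)[C@H](CO[Si](c1ccccc1)(c1ccccc1)C(C)(C)C)[C@H](C(O)CO)CO[Si](c1ccccc1)(c1ccccc1)C(C)(C)C
F10 | step 3 | (2S,3S)-2,3-divinylbutanedioic acid | C=C[C@H](C(=O)O)[C@H](C=C)C(=O)O
F11 | step 1 | (R)-4-benzyl-3-[(E)-but-2-enoyl]oxazolidin-2-one | C/C=C/C(=O)N1[C@H](Cc2ccccc2)COC1=O
A1 | alternative 1 | dimethyl 2,5-trans-4,5-trans-2,5-bis[4-(benzyloxy)-3,5-dimethoxyphenyl]-4-vinyltetrahydrofuran-3,3-dicarboxylate | COc1cc([C@@H]2O[C@@H](c3cc(OC)c(OCc4ccccc4)c(OC)c3)[C@H](C=C)C2(C(=O)OC)C(=O)OC)cc(OC)c1OCc1ccccc1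
A2 | alternative 1 | trans-2-[4-(benzyloxy)-3,5-dimethoxyphenyl]-3-vinyloxirane, single enantiomer | C=C[C@@H]1O[C@H]1c1cc(OC)c(OCc2ccccc2)c(OC)c1
A3 | alternative 1 | dimethyl 2-[4-(benzyloxy)-3,5-dimethoxybenzylidene]malonate | COC(=O)C(=Cc1cc(OC)c(OCc2ccccc2)c(OC)c1)C(=O)OC
A4 | alternative 2 | dimethyl all-trans-2,5-bis(4-hydroxy-3,5-dimethoxyphenyl)tetrahydrofuran-3,4-dicarboxylate | COc1cc([C@@H]2O[C@@H](c3cc(OC)c(O)c(OC)c3)[C@H](C(=O)OC)[C@H]2C(=O)OC)cc(OC)c1O
A5 | alternative 2 | dimethyl all-trans-3,4-bis(4-hydroxy-3,5-dimethoxyphenyl)cyclobutane-1,2-dicarboxylate, single enantiomer | COc1cc([C@@H]2[C@@H](c3cc(OC)c(O)c(OC)c3)[C@H](C(=O)OC)[C@H]2C(=O)OC)cc(OC)c1O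
A6 | alternative 2 | methyl (E)-3-(4-hydroxy-3,5-dimethoxyphenyl)acrylate (methyl sinapate) | COC(=O)/C=C/c1cc(OC)c(O)c(OC)c1
A7 | alternative 3 | all-trans 2-(4-hydroxy-3,5-dimethoxyphenyl)-5-[4-(benzyloxy)-3,5-dimethoxyphenyl]-3,4-bis[(tert-butyldimethylsilyloxy)methyl]tetrahydrofuran | COc1cc([C@@H]2O[C@@H](c3cc(OC)c(OCc4ccccc4)c(OC)c3)[C@H](CO[Si](C)(C)C(C)(C)C)[C@H]2CO[Si](C)(C)C(C)(C)C)cc(OC)c1O
A8 | alternative 3 | 4-{4-[4-(benzyloxy)-3,5-dimethoxyphenyl]-4-hydroxy-2,3-bis[(tert-butyldimethylsilyloxy)methyl]butyl}-2,6-dimethoxyphenol, configuration as in the SMILES | COc1cc(C[C@H](CO[Si](C)(C)C(C)(C)C)[C@@H](CO[Si](C)(C)C(C)(C)C)[C@@H](O)c2cc(OC)c(OCc3ccccc3)c(OC)c2)cc(OC)c1O
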